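## The problem

Leoligin (11) is a monocyclic lignan. A single tetrahydrofuran ring (O1, C2–C5) carries a 3,4-dimethoxyphenyl group on C2, an angeloyloxymethyl arm (C6) on C3 and a 3,4-dimethoxybenzyl arm (C7 plus aryl) on C4. The three ring stereocentres are contiguous, (2S,3R,4R): the C2 aryl group is trans to the C3 arm and the C3 and C4 arms are cis. That cis pair of carbon arms is not reached by equilibration, so it has to come from a kinetically controlled ring closure. Only C2 is a C–O centre that asymmetric catalysis can deliver directly; C3 and C4 are all-carbon methines and are best set relative to C2. Three functions restrict the reagents. The C2 benzylic ether, with its electron-rich ring, ionises in strong acid and is cleaved by hydrogenolysis. Both veratryl rings are sensitive to oxidants. The angelate isomerises to the tiglate whenever its carbonyl group is activated, so the ester must be made last and without acyl activation. The enabling feature is that C3 and C4 are neighbours, each with a one-carbon arm, that C5–C4–C7 attached to O1 is a masked O-allyl group, and that C7 bears an aryl ring. A planar radical at C3 can therefore close onto an O1-allyl ether at C4, and the radical left at C7 can be arylated in the same operation, with C2 alone dictating the outcome.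

## Retrosynthesis

**Ester.** The C6–O bond of the angelate is cut first, giving alcohol 9 and angelic acid 10. Forming this bond by displacement at C6 (Mitsunobu) rather than by acylation keeps the Z-enoate away from any activated acyl intermediate. The forward step only has to tolerate a β-branched primary carbon.

**Silyl ether.** Alcohol 9 is traced to its tert-butyldimethylsilyl ether 8. The silyl group is needed because a free hydroxyl next to the radical carbon would complicate the halide synthesis; it is removed by fluoride under conditions that leave the benzylic ether alone.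

**Ring and aryl group.** In 8 the C3–C4 bond and the C7–aryl bond are cut together, leading to the acyclic β-iodo allyl ether 6 and 4-iodo-1,2-dimethoxybenzene 7. Cutting only C7–aryl would leave a 4-halomethyl tetrahydrofuran whose three stereocentres are still unsolved. Cutting only C3–C4 would require a second veratryl alkene to be built beforehand. The double cut removes the ring, two skeletal bonds and two stereocentres, and leaves an allyl group and a commercial aryl iodide. The forward reaction must generate the C3 radical, close the ring 5-exo before nickel intercepts the radical, and relay the configuration of C2 to C3 and C4.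

**Iodide.** The C–I bond of 6 is traced to the C–O bond of secondary alcohol 5. Because the iodine-bearing carbon becomes planar in the key step, the displacement needs no stereochemical fidelity, only chemoselectivity.

**Silylation.** Alcohol 5 comes from diol 4 by silylation of the primary hydroxyl, a purely steric differentiation.

**Benzylic ether.** The benzylic C–O bond of 4 is cut to epoxy alcohol 2 and allyl alcohol 3. Opening the epoxide at the aryl-bearing carbon installs the allyl ether and the future C2 configuration in one step, and leaves the neighbouring hydroxyl exactly where the iodide is needed. The forward reaction must go with inversion; the syn diol from any retentive leakage carries the wrong benzylic configuration and is removed as a diastereomer at this stage, which protects the enantiopurity of everything downstream.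

**Epoxide.** Epoxy alcohol 2 is the Sharpless epoxide of the commercial cinnamyl alcohol 1. This is the only absolute stereochemical input of the route and it is catalytic.

## Roads not taken

Alternative 1: The cut is O1–C2 and C3–C4. (E)-3-(3,4-Dimethoxyphenyl)prop-2-enal A1 and 3-(3,4-dimethoxyphenyl)prop-2-yn-1-ol A2 would be combined under a diarylprolinol silyl ether and Pd(PPh3)4. Reversible oxa-Michael addition to the iminium ion makes O1–C2, and the enamine then closes 5-exo-dig onto the metal-activated alkyne to make C3–C4, giving the benzylidene aldehyde A3.
- Merits: two achiral partners, a catalytic asymmetric ring construction, both aryl rings in place, and C2 and C3 set together. On paper the route is shorter than the chosen one (key step, alkene reduction, aldehyde reduction, esterification), and in step count it is the better plan.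
- Weak points: the alkyne is internal and aryl-substituted, a less reactive partner for enamine carbocyclisation than a terminal alkyne. C4 is not set in the key step; it must come from hydrogenation of the exocyclic styrenyl alkene of A3 from the face anti to the C3 arm. A hydroxyl- or carbonyl-directed reduction would give the wrong 3,4-trans isomer, and hydrogenation over Pd/C endangers the C2 benzylic C–O bond.
- Comparison: the chosen plan sets against its extra steps that C3 and C4 are both fixed in the ring-forming event, with no reduction near the benzylic ether.

Alternative 2: The cut is C2–C3 and C4–C5. A carbonyl ylide released by CsF from the α-chloro silylmethyl ether A4 would add across the C=C of the menthyloxy butenolide A5 to give the cis-fused furofuranone A6.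
- Merits: the ring fusion guarantees the 3,4-cis relationship by constraint rather than by a transition-state preference, which is more secure than in the chosen plan. The menthyloxy group is a well-understood director of facial selectivity, and C6 and C7 arrive already differentiated as lactone and acetal.
- Weak points: the regiochemistry of an unsymmetrical, non-stabilised ylide across the butenolide is not assured, and exo/endo selectivity decides the 2,3 relationship. The ylide precursor A4 is a labile α-chloro ether and the auxiliary is stoichiometric. The endgame is long: lactone reduction, unmasking of C7, addition of an aryl nucleophile, and removal of the new benzylic hydroxyl at C7 in the presence of the equally benzylic C2–O bond.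
- Comparison: the chosen plan forms the C7–aryl bond at the correct oxidation level in the key step and avoids that deoxygenation.

Alternative 3: The cut is C3–C4, made by ring contraction. Irradiation of the diazo ketone A7 in methanol expels N2, the benzyl-bearing carbon migrates with retention to the carbene carbon, and the ketene is trapped as the ester A8.
- Merits: C2 can come from an enantioselective hetero-Diels–Alder construction of the pyranone. The benzyl-bearing carbon can be equilibrated to the 2,5-trans diequatorial arrangement in the six-membered ketone before contraction, so C4 is under thermodynamic control, a firmer basis than the kinetic control of the chosen plan.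
- Weak points: C3 is created by protonation of the ketene-derived enol and is not controlled by the rearrangement; the target needs the ester cis to the benzyl group. Diazo transfer next to a β-aryl-β-alkoxy ketone invites retro-oxa-Michael ring opening and loss of C2. The veratryl chromophores compete for light. The sequence (pyranone, benzylation, diazo transfer, contraction, ester reduction, esterification) is no shorter.
- Comparison: the chosen plan sets C3 and C4 in one step from C2 and needs no photochemistry.

Key step: step 5

Remark on the chemistry: iodide 6 is written as the epimer expected from clean inversion. Its iodine-bearing carbon becomes a planar radical in step 5, so any epimerisation there by iodide exchange is without consequence. Compounds 1, 3, 7 and 10 are commercial.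

## Route

Step 1
Reactants: 1 (E)-3-(3,4-dimethoxyphenyl)prop-2-en-1-ol
Product: 2 [(2S,3S)-3-(3,4-dimethoxyphenyl)oxiran-2-yl]methanol
Conditions: Ti(OiPr)4 (10 mol%), L-(+)-diisopropyl tartrate (12 mol%), t-BuOOH (2 equiv, decane), 4 Å MS, CH2Cl2, −20 °C; basic work-up
Reagents that add atoms: tert-butyl hydroperoxide, CC(C)(C)OO
Why: Sharpless asymmetric epoxidation; the titanium tartrate complex binds the allylic hydroxyl and delivers the peroxide oxygen to one face of the E-alkene, and L-(+)-tartrate esters are expected to give the (2S,3S)-epoxide from (E)-3-arylallyl alcohols, fixing both epoxide carbons; the cold, non-acidic medium spares the acid-labile aryl epoxide.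

Step 2
Reactants: 2 [(2S,3S)-3-(3,4-dimethoxyphenyl)oxiran-2-yl]methanol, 3 prop-2-en-1-ol (allyl alcohol)
Product: 4 (2S,3R)-3-(3,4-dimethoxyphenyl)-3-(prop-2-en-1-yloxy)propane-1,2-diol
Conditions: BF3·OEt2 (5 mol%), allyl alcohol (10 equiv), CH2Cl2, −40 to −20 °C; Et3N quench
Reagents that add atoms: none
Why: Lewis-acid-catalysed epoxide alcoholysis; BF3 coordination polarises the benzylic C–O bond, which the electron-rich ring weakens further, so allyl alcohol should enter only at the aryl-bearing carbon and anti to the departing oxygen (inversion), giving the anti diol with the benzylic configuration of the target. Low temperature and excess nucleophile favour the invertive pathway, and the syn diol from any retentive leakage is a diastereomer removed by chromatography.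

Step 3
Reactants: 4 (2S,3R)-3-(3,4-dimethoxyphenyl)-3-(prop-2-en-1-yloxy)propane-1,2-diol
Product: 5 (2S,3R)-1-[(tert-butyldimethylsilyl)oxy]-3-(3,4-dimethoxyphenyl)-3-(prop-2-en-1-yloxy)propan-2-ol
Conditions: TBSCl (1.05 equiv), imidazole, CH2Cl2, 0 °C
Reagents that add atoms: tert-butyldimethylsilyl chloride, CC(C)(C)[Si](C)(C)Cl
Why: Silylation of a 1,2-diol with one equivalent of a bulky silyl chloride is selective for the primary hydroxyl on steric grounds; no stereocentre is touched.

Step 4
Reactants: 5 (2S,3R)-1-[(tert-butyldimethylsilyl)oxy]-3-(3,4-dimethoxyphenyl)-3-(prop-2-en-1-yloxy)propan-2-ol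
Product: 6 tert-butyl{[(2R,3R)-3-(3,4-dimethoxyphenyl)-2-iodo-3-(prop-2-en-1-yloxy)propyl]oxy}dimethylsilane
Conditions: PPh3, I2, imidazole, toluene, 70 °C
Reagents that add atoms: iodine, II
Why: Appel-type iodination; the secondary hydroxyl becomes an alkoxyphosphonium ion that iodide displaces with inversion. The configuration made here is erased in step 5, the benzylic centre is not involved, and imidazole buffers the medium so that the silyl and benzylic ethers should survive.

Step 5
Reactants: 6 tert-butyl{[(2R,3R)-3-(3,4-dimethoxyphenyl)-2-iodo-3-(prop-2-en-1-yloxy)propyl]oxy}dimethylsilane, 7 4-iodo-1,2-dimethoxybenzene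
Product: 8 tert-butyl{[(2S,3R,4R)-4-(3,4-dimethoxybenzyl)-2-(3,4-dimethoxyphenyl)tetrahydrofuran-3-yl]methoxy}dimethylsilane
Conditions: NiI2 (10 mol%), 4,4′-di-tert-butyl-2,2′-bipyridine (10 mol%), Mn powder (3 equiv), 7 (1.5 equiv), N,N-dimethylacetamide, 25 °C
Reagents that add atoms: none
Why: Mn reduces NiI2/4,4′-di-tert-butyl-2,2′-bipyridine to low-valent nickel, which adds oxidatively to aryl iodide 7 to give an aryl–nickel iodide (divalent nickel) and, as monovalent nickel, abstracts iodine from 6 to release the secondary C3 radical; the closest known reaction type is the nickel-catalysed reductive cyclisation–arylation of alkene-tethered alkyl halides (β-halo ethers and acetals) with aryl iodides. The radical is planar, so the configuration of the C–I carbon of 6 is irrelevant, and it closes the tetrahydrofuran ring by 5-exo-trig attack on the internal carbon of the O-allyl group (C3–C4), a unimolecular closure that for a 3-oxa-5-hexenyl radical should outrun bimolecular capture by nickel. The ring should form through a chair-like transition state with the C2 aryl group pseudo-equatorial and the CH2OSi arm on the radical carbon anti to it, so the one existing stereocentre, C2, sets C3 (2,3-trans) and C4 (2,4-trans, hence 3,4-cis), the usual preference of 1,2-disubstituted hexenyl radicals. The primary C7 radical left outside the ring is captured by the aryl–nickel iodide, and reductive elimination from the resulting trivalent nickel forms the C7–aryl bond and returns monovalent nickel to the cycle. The step needs cyclisation before arylation, which the fast ring closure and the low NiI2 loading secure; cross-coupling rather than homocoupling, which the different activation modes of the aryl and alkyl iodides and the excess of 7 secure; and diastereocontrol, which rests on the C2 aryl group. The silyl ether, the aryl methyl ethers and the benzylic ether are inert to Mn and the neutral amide solvent.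

Step 6
Reactants: 8 tert-butyl{[(2S,3R,4R)-4-(3,4-dimethoxybenzyl)-2-(3,4-dimethoxyphenyl)tetrahydrofuran-3-yl]methoxy}dimethylsilane
Product: 9 [(2S,3R,4R)-4-(3,4-dimethoxybenzyl)-2-(3,4-dimethoxyphenyl)tetrahydrofuran-3-yl]methanol
Conditions: Bu4NF, THF, 0 °C to rt
Reagents that add atoms: none
Why: Fluoride-induced silyl ether cleavage driven by the Si–F bond; the near-neutral conditions leave the benzylic ether and the three stereocentres untouched.

Step 7
Reactants: 9 [(2S,3R,4R)-4-(3,4-dimethoxybenzyl)-2-(3,4-dimethoxyphenyl)tetrahydrofuran-3-yl]methanol, 10 (2Z)-2-methylbut-2-enoic acid (angelic acid)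
Product: 11 leoligin, [(2S,3R,4R)-4-(3,4-dimethoxybenzyl)-2-(3,4-dimethoxyphenyl)tetrahydrofuran-3-yl]methyl (2Z)-2-methylbut-2-enoate
Conditions: PPh3, diisopropyl azodicarboxylate, THF, 0 °C to rt
Reagents that add atoms: none
Why: Mitsunobu esterification; the primary alcohol is activated as its alkoxyphosphonium ion and displaced at C6 by angelate, so the acyl carbon is never activated and the Z-enoate has no addition–elimination route to the tiglate. The reacting carbon is a CH2 group, so no stereocentre is affected.

## Compound list

1 | (E)-3-(3,4-dimethoxyphenyl)prop-2-en-1-ol | COc1ccc(/C=C/CO)cc1OC | starting material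
2 | [(2S,3S)-3-(3,4-dimethoxyphenyl)oxiran-2-yl]methanol | OC[C@@H]1O[C@H]1c1ccc(OC)c(OC)c1 | intermediate
3 | prop-2-en-1-ol (allyl alcohol) | C=CCO | starting material
4 | (2S,3R)-3-(3,4-dimethoxyphenyl)-3-(prop-2-en-1-yloxy)propane-1,2-diol | C=CCO[C@H](c1ccc(OC)c(OC)c1)[C@@H](O)CO | intermediate
5 | (2S,3R)-1-[(tert-butyldimethylsilyl)oxy]-3-(3,4-dimethoxyphenyl)-3-(prop-2-en-1-yloxy)propan-2-ol | C=CCO[C@H](c1ccc(OC)c(OC)c1)[C@@H](O)CO[Si](C)(C)C(C)(C)C | intermediate
6 | tert-butyl{[(2R,3R)-3-(3,4-dimethoxyphenyl)-2-iodo-3-(prop-2-en-1-yloxy)propyl]oxy}dimethylsilane | C=CCO[C@H](c1ccc(OC)c(OC)c1)[C@H](I)CO[Si](C)(C)C(C)(C)C | intermediate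
7 | 4-iodo-1,2-dimethoxybenzene | COc1ccc(I)cc1OC | starting material
8 | tert-butyl{[(2S,3R,4R)-4-(3,4-dimethoxybenzyl)-2-(3,4-dimethoxyphenyl)tetrahydrofuran-3-yl]methoxy}dimethylsilane | CC(C)(C)[Si](C)(C)OC[C@H]1[C@@H](Cc2ccc(OC)c(OC)c2)CO[C@@H]1c1ccc(OC)c(OC)c1 | intermediate
9 | [(2S,3R,4R)-4-(3,4-dimethoxybenzyl)-2-(3,4-dimethoxyphenyl)tetrahydrofuran-3-yl]methanol | OC[C@H]1[C@@H](Cc2ccc(OC)c(OC)c2)CO[C@@H]1c1ccc(OC)c(OC)c1 | intermediate
10 | (2Z)-2-methylbut-2-enoic acid (angelic acid) | C/C=C(/C)C(=O)O | starting material
11 | leoligin, [(2S,3R,4R)-4-(3,4-dimethoxybenzyl)-2-(3,4-dimethoxyphenyl)tetrahydrofuran-3-yl]methyl (2Z)-2-methylbut-2-enoate | C/C=C(/C)C(=O)OC[C@H]1[C@@H](Cc2ccc(OC)c(OC)c2)CO[C@@H]1c1ccc(OC)c(OC)c1 | target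

## Step count and least certain steps

Total steps: 7. Longest linear sequence: 7 steps (1 to 11).

**Step 5 (key step).** Three processes could undermine it:
- capture of the C3 radical by nickel before ring closure, leading to direct arylation at C3 or, after reduction, to β-alkoxy elimination with loss of the allyloxy group;
- incomplete relay of the C2 configuration, since the 3,4-cis preference is a transition-state preference and not a constraint;
- homocoupling of the aryl iodide and hydrodeiodination, which would consume the partners.

Fallback, from 6 back to 8: the aryl ring is placed on the alkene first and the ring is then closed by a tin hydride chain. Cross-metathesis of 6 with 4-ethenyl-1,2-dimethoxybenzene, using the second-generation Grubbs catalyst (H2IMes)(PCy3)Cl2Ru=CHPh in CH2Cl2 at 40 °C, should give the cinnamyl ether iodide F1. Slow addition of Bu3SnH and azobisisobutyronitrile to F1 in toluene at 80 °C generates the same C3 radical, which closes 5-exo onto the styrenyl alkene through the same chair-like transition state. The benzylic C7 radical is reduced by the stannane, giving 8.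

**Step 4.** Displacement at a secondary carbon flanked by two oxygen-bearing carbons is slow. Participation of the neighbouring electron-rich aryl ring (1,2-aryl shift towards an oxocarbenium ion), elimination, or partial loss of the silyl group could compete with substitution.

Fallback, from 4 back to 9: this avoids the displacement altogether and makes the C3 radical from an epoxide.
- Cross-metathesis of diol 4 with 4-ethenyl-1,2-dimethoxybenzene (same ruthenium catalyst) should give the cinnamyl ether diol F2.
- Selective tosylation of the primary hydroxyl (TsCl, Et3N, Bu2SnO cat., CH2Cl2) gives the monotosylate F3.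
- K2CO3 in methanol closes the terminal epoxide F4.
- Cp2TiCl, generated from Cp2TiCl2 and Zn dust in THF (trivalent titanium), opens the epoxide homolytically at its secondary carbon to a β-titanoxy C3 radical. This cyclises 5-exo onto the cinnamyl ether; the benzylic radical is reduced by a second equivalent of Cp2TiCl and protonated on acidic work-up, delivering alcohol 9 directly.

**Step 2.** Partial ionisation of the Lewis-acid-bound epoxide to a benzylic cation would erode the stereospecificity of the opening; acid-induced rearrangement of the epoxide is a second loss pathway. Any syn diol not removed would lower the enantiopurity of all later compounds.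

Fallback, from 2 back to 4: the bond is formed by an anionic displacement instead.
- Tritylation of 2 (Ph3CCl, Et3N, 4-dimethylaminopyridine, CH2Cl2) gives the trityl ether F5; this blocks Payne rearrangement.
- Sodium allyloxide (NaH in allyl alcohol 3, 50 °C) should open F5 at the benzylic carbon with inversion, because the other epoxide carbon is deactivated by the adjacent C–O bond, giving the allyl ether F6.
- Brief treatment with TsOH (cat.) in methanol at 0 °C removes the trityl group and returns diol 4.

**Step 7.** Displacement at the β-branched primary carbon may be slow. Reversible conjugate addition of the phosphine to the enoate could then isomerise Z to E, or the acid could be diverted to its anhydride.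

Fallback, from 9 back to 11: the Z-alkene is built after the ester bond. Esterification of 9 with 2-[bis(2,2,2-trifluoroethoxy)phosphoryl]propanoic acid (N-ethyl-N′-(3-dimethylaminopropyl)carbodiimide hydrochloride, 4-dimethylaminopyridine, CH2Cl2) gives the phosphonopropanoate F7. Still–Gennari olefination of F7 with acetaldehyde (KN(SiMe3)2, 18-crown-6, THF, −78 °C) should give the Z-trisubstituted enoate 11 under kinetic control.

Further compounds

F1 | step 5 | tert-butyl{[(2R,3R)-3-(3,4-dimethoxyphenyl)-3-{[(2E)-3-(3,4-dimethoxyphenyl)prop-2-en-1-yl]oxy}-2-iodopropyl]oxy}dimethylsilane | COc1ccc(/C=C/CO[C@H](c2ccc(OC)c(OC)c2)[C@H](I)CO[Si](C)(C)C(C)(C)C)cc1OC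
F2 | step 4 | (2S,3R)-3-(3,4-dimethoxyphenyl)-3-{[(2E)-3-(3,4-dimethoxyphenyl)prop-2-en-1-yl]oxy}propane-1,2-diol | COc1ccc(/C=C/CO[C@H](c2ccc(OC)c(OC)c2)[C@@H](O)CO)cc1OC
F3 | step 4 | (2S,3R)-3-(3,4-dimethoxyphenyl)-3-{[(2E)-3-(3,4-dimethoxyphenyl)prop-2-en-1-yl]oxy}-2-hydroxypropyl 4-methylbenzenesulfonate | COc1ccc(/C=C/CO[C@H](c2ccc(OC)c(OC)c2)[C@@H](O)COS(=O)(=O)c2ccc(C)cc2)cc1OC
F4 | step 4 | (2S)-2-[(R)-(3,4-dimethoxyphenyl){[(2E)-3-(3,4-dimethoxyphenyl)prop-2-en-1-yl]oxy}methyl]oxirane | COc1ccc(/C=C/CO[C@H](c2ccc(OC)c(OC)c2)[C@@H]2CO2)cc1OC
F5 | step 2 | (2S,3S)-2-(3,4-dimethoxyphenyl)-3-[(triphenylmethoxy)methyl]oxirane | C(c1ccccc1)(c1ccccc1)(c1ccccc1)OC[C@@H]1O[C@H]1c1ccc(OC)c(OC)c1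
F6 | step 2 | (2S,3R)-3-(3,4-dimethoxyphenyl)-3-(prop-2-en-1-yloxy)-1-(triphenylmethoxy)propan-2-ol | C=CCO[C@H](c1ccc(OC)c(OC)c1)[C@@H](O)COC(c1ccccc1)(c1ccccc1)c1ccccc1
F7 | step 7 | [(2S,3R,4R)-4-(3,4-dimethoxybenzyl)-2-(3,4-dimethoxyphenyl)tetrahydrofuran-3-yl]methyl 2-[bis(2,2,2-trifluoroethoxy)phosphoryl]propanoate (mixture of epimers at the phosphonate-bearing carbon) | CC(C(=O)OC[C@H]1[C@@H](Cc2ccc(OC)c(OC)c2)CO[C@@H]1c1ccc(OC)c(OC)c1)P(=O)(OCC(F)(F)F)OCC(F)(F)F
A1 | alternative 1 | (E)-3-(3,4-dimethoxyphenyl)prop-2-enal | COc1ccc(/C=C/C=O)cc1OC
A2 | alternative 1 | 3-(3,4-dimethoxyphenyl)prop-2-yn-1-ol | COc1ccc(C#CCO)cc1OC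
A3 | alternative 1 | (2S,3S,4E)-4-(3,4-dimethoxybenzylidene)-2-(3,4-dimethoxyphenyl)tetrahydrofuran-3-carbaldehyde (2,3-trans) | O=C[C@H]1/C(=C\c2ccc(OC)c(OC)c2)CO[C@@H]1c1ccc(OC)c(OC)c1
A4 | alternative 2 | 4-{chloro[(trimethylsilyl)methoxy]methyl}-1,2-dimethoxybenzene (racemic) | COc1ccc(C(Cl)OC[Si](C)(C)C)cc1OC
A5 | alternative 2 | (5S)-5-{[(1S,2R,5S)-5-methyl-2-(propan-2-yl)cyclohexyl]oxy}furan-2(5H)-one | O=C1C=C[C@@H](O[C@H]2C[C@@H](C)CC[C@@H]2C(C)C)O1
A6 | alternative 2 | cis-fused 6-(3,4-dimethoxyphenyl)-3-{[(1S,2R,5S)-5-methyl-2-(propan-2-yl)cyclohexyl]oxy}tetrahydro-1H,3H-furo[3,4-c]furan-1-one, aryl exo, ring carbons configured as C2, C3 and C4 of the target | O=C1[C@H]2[C@H](CO[C@@H]2c3ccc(OC)c(OC)c3)[C@@H](O[C@H]4C[C@@H](C)CC[C@@H]4C(C)C)O1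
A7 | alternative 3 | 2,5-trans-3-diazo-5-(3,4-dimethoxybenzyl)-2-(3,4-dimethoxyphenyl)tetrahydro-4H-pyran-4-one, both stereocentres as in the target | [N-]=[N+]=C1C(=O)[C@@H](Cc2ccc(OC)c(OC)c2)CO[C@@H]1c1ccc(OC)c(OC)c1
A8 | alternative 3 | methyl (2S,3S,4R)-4-(3,4-dimethoxybenzyl)-2-(3,4-dimethoxyphenyl)tetrahydrofuran-3-carboxylate | COC(=O)[C@H]1[C@@H](Cc2ccc(OC)c(OC)c2)CO[C@@H]1c1ccc(OC)c(OC)c1
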